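I decided to reckon each flask as a fraction of its own charge, and to ask what fraction of the starting material stays behind rather than what fraction is made.

in all of them: free catalyst 51 µM
- Saturday's: starting material 0.041 M; gas phase 4 mM (held); run made earlier
- Friday's: starting material 0.17 M; gas phase 4 mM (held); run made earlier
- gamma: starting material 0.030 M; gas phase 4.0 mM (held); time 3.0 h
- delta: starting material 0.060 M; gas phase 4.0 mM (held); time 3.0 h
- theta: starting material 0.15 M; gas phase 4.0 mM (held); time 3.0 h

- Saturday's (time / h: target / %): 0.417: 17.6; 0.833: 5.0; 1.33: 3.7; 1.50: 3.7; 2.00: 3.3; 2.50: 3.1; 3.00: 3.1
- Friday's (time / h: target / %): 0.250: 8.1; 0.333: 9.2; 0.500: 7.9; 0.833: 3.1; 1.33: 1.0; 2.00: 1.2; 3.00: 1.4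

(standard deviation of a reading: 0.3 percentage points)

- what was read earlier has a scatter of 0.3 percentage points, one standard deviation
- at the start none of the gas phase is in solution
- "hardly changes" means that all values lie within two and a half points (for a concentration: within two and a half percent of the largest)

- [target] at the end for gamma, delta, theta, in this order
- the shape of the row from first to last (hardly changes / rises all the way / falls, then rises / rises, then falls / falls all the way)

The flask starts with none of the gas phase in solution, yet by 0.250 h Friday's run already read 8.1 % of its charge as target. In the middle of the run the readings turn. Friday's stood at 9.2 % at 0.333 h, and Saturday's fell from 17.6 % at 0.417 h to 5.0 % at 0.833 h, so I supposed that target was passing into something I could not read. By the end the readings lie nearly flat: Saturday's gave 3.1 % and 3.1 %, while Friday's moved by 0.4 percentage points over its last readings against a scatter of 0.3 points.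

I therefore took the late target as a fixed share of whatever had reacted, and I let the fraction left grow with the charge as charge divided by charge plus a constant. That constant is the balance charge, the charge of which, with this free catalyst charge and this gas level held, as much stays behind as reacts. This form was my assumption, not something the readings showed. The last readings of the two runs, with their scatter, then give an estimated share of 5.05 % and an estimated balance charge of 0.0652 M. On this assumption I reckoned the starting material left in Saturday's run at 38.6 % of its charge and in Friday's at 72.3 %.

For gamma, delta and theta I expected target at 3.46 %, 2.63 % and 1.53 % of the charge. That is 0.00104 M, 0.00158 M and 0.00230 M, rising from first to last.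

The forecast gave 0.00115 M, 0.00145 M and 0.0022 M, rises all the way, as “an empirical interpolation between two points”, which is higher than mine for gamma and lower for delta and theta.

The flask gave 0.00110 M, 0.00167 M and 0.00238 M, a row that rises all the way, by this scheme:

    starting material + dissolved gas + free catalyst → free catalyst + target (k = 1.00 × 10⁵ M⁻² s⁻¹)
    target ⇌ isomer of the product (K = 22.0, k = 0.110 min⁻¹)
    free catalyst → spent catalyst (k = 0.150 min⁻¹)
    gas phase ⇌ dissolved gas, rate k4*(csat - [dissolved gas]) (kL = 0.510 min⁻¹)

At the end, gamma, delta and theta held 15.9 %, 36.2 % and 63.5 % of their charge as starting material. The balance charge of 0.0652 M puts the fraction left in theta at 69.7 %, against 63.5 % in the flask, and in delta at 47.9 %, against 36.2 %.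

All runs are calculated from invented constants, and the scatter is random.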